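**Retrosynthetic overview**
- Last C–C bond: Suzuki coupling joins C2 of an α-iodoenone (ring fragment) to an alkenyl boronate that already carries the chlorovinyl unit and the whole amide chain.
- Amide bond: (4E,7S)-7-methoxydodec-4-enoic acid plus (Z)-2-bromo-3-chloroallylamine, the latter from N-propargylphthalimide (alkyne chlorination, palladium-catalysed anti-hydrobromination, Gabriel release).
- Acid: Johnson–Claisen rearrangement sets the (E)-olefin; C7 comes from Noyori hydrogenation of methyl 3-oxooctanoate.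
- Ring (the only ring, closed first in its own branch): intramolecular aldol condensation of (S)-2-methyl-5-oxohexanal (organocatalytic Michael adduct of propanal and methyl vinyl ketone) gives (S)-4-methylcyclohexenone; MeLi addition, oxidative 1,3-transposition and α-iodination follow.

Assumption: the SMILES is read as (7S) in the chain, (S) at the ring methyl carbon, (4E) chain alkene and Cl cis to the ring on the chlorovinyl group ((E) by CIP); catalysts, reagents and solvents carry no compound numbers.

**Ring fragment**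

Step 1
Reactants: 1 propanal; 2 methyl vinyl ketone (but-3-en-2-one)
Product: 3 (2S)-2-methyl-5-oxohexanal
Conditions: (R)-2-[methoxy(diphenyl)methyl]pyrrolidine (5 mol %), ethyl 3,4-dihydroxybenzoate (20 mol %), neat, 4 °C, 36 h
Reagents that add atoms: none
Why: Enamine-catalysed asymmetric Michael addition in which the CPh2OMe group blocks one face of the (E)-enamine of propanal, so the (R)-catalyst gives the (2S)-aldehyde (the (S)-catalyst is known to give the mirror-image sense).

Step 2
Reactants: 3 (2S)-2-methyl-5-oxohexanal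
Product: 5 (4S)-4-methylcyclohex-2-en-1-one, via aldol adduct 4 (not isolated)
Conditions: LiOH·H2O (0.1 equiv), iPrOH, 0 °C → rt
Reagents that add atoms: none
Why: Intramolecular aldol condensation in which the methyl-ketone enolate attacks the aldehyde (the only pairing that gives a six-membered ring) and the aldol loses water by E1cB, while catalytic base at low temperature keeps the aldehyde α-centre, which becomes C4, from epimerising.

Step 3
Reactants: 5 (4S)-4-methylcyclohex-2-en-1-one
Product: 6 (4S)-1,4-dimethylcyclohex-2-en-1-ol (both C1 epimers)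
Conditions: MeLi (1.2 equiv), Et2O, −78 °C; then H2O
Reagents that add atoms: methyllithium [Li]C
Why: 1,2-Addition of the organolithium to the enone carbonyl is faster than γ-deprotonation at −78 °C, so C4 is untouched, and the new carbinol centre is destroyed in the next step.

Step 4
Reactants: 6 (4S)-1,4-dimethylcyclohex-2-en-1-ol
Product: 7 (6S)-3,6-dimethylcyclohex-2-en-1-one
Conditions: pyridinium chlorochromate (C5H5NH)[CrO3Cl] (2 equiv), Celite, CH2Cl2, rt
Reagents that add atoms: pyridinium chlorochromate [O-][Cr](=O)(=O)Cl.c1cc[nH+]cc1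
Why: Dauben–Babler oxidative 1,3-transposition, in which the tertiary allylic chromate ester undergoes a [3,3] shift (the new carbonyl oxygen comes from chromate) and is then oxidised, placing the carbonyl next to the methyl stereocentre without enolising it.

Step 5
Reactants: 7 (6S)-3,6-dimethylcyclohex-2-en-1-one
Product: 8 (6S)-2-iodo-3,6-dimethylcyclohex-2-en-1-one
Conditions: I2 (2 equiv), DMAP (0.2 equiv), pyridine/CH2Cl2 (1:1), rt, dark
Reagents that add atoms: iodine II
Why: Johnson α-iodination of an enone (amine conjugate addition, iodination of the enolate, E1cB loss of the amine) under weakly basic conditions that leave C6 configurationally intact.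

**Acid fragment**

Step 6
Reactants: 9 methyl 3-oxooctanoate
Product: 10 methyl (3S)-3-hydroxyoctanoate
Conditions: H2 (50 atm), RuCl2[(S)-BINAP] (0.2 mol %), MeOH, 50 °C
Reagents that add atoms: none
Why: Noyori asymmetric hydrogenation of a β-keto ester, in which the (S)-BINAP ruthenium catalyst gives the (3S)-alcohol (the (R)-ligand is known to give (R)-3-hydroxy esters).

Step 7
Reactants: 10 methyl (3S)-3-hydroxyoctanoate
Product: 11 methyl (3S)-3-methoxyoctanoate
Conditions: MeI (10 equiv), Ag2O (2 equiv), 4 Å molecular sieves, Et2O, 40 °C, dark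
Reagents that add atoms: iodomethane CI
Why: Purdie methylation is a non-basic O-alkylation that avoids retro-aldol cleavage and β-elimination of the β-hydroxy ester and does not touch the stereocentre.

Step 8
Reactants: 11 methyl (3S)-3-methoxyoctanoate
Product: 12 (3S)-3-methoxyoctanal
Conditions: iBu2AlH (1.1 equiv), CH2Cl2, −78 °C; then MeOH, aq. KNaC4H4O6 (potassium sodium tartrate)
Reagents that add atoms: none
Why: Partial ester reduction, because the tetrahedral aluminium hemiacetal is stable at −78 °C and releases the aldehyde only on work-up.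

Step 9
Reactants: 12 (3S)-3-methoxyoctanal
Product: 13 (5S)-5-methoxydec-1-en-3-ol (both C3 epimers)
Conditions: CH2=CHMgBr (1.3 equiv), THF, −78 → 0 °C; then H2O
Reagents that add atoms: vinylmagnesium bromide C=C[Mg]Br
Why: Grignard 1,2-addition to the aldehyde, where the epimer mixture at the new carbinol is of no consequence because that carbon becomes sp2 in the next step.

Step 10
Reactants: 13 (5S)-5-methoxydec-1-en-3-ol
Product: 15 ethyl (4E,7S)-7-methoxydodec-4-enoate, via ketene acetal 14 (not isolated)
Conditions: CH3C(OEt)3 (6 equiv), EtCO2H (0.1 equiv), 140 °C, EtOH distilled off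
Reagents that add atoms: triethyl orthoacetate CCOC(C)(OCC)OCC
Why: Johnson–Claisen rearrangement through a chair transition state with the alkyl chain equatorial gives the (E)-γ,δ-unsaturated ester and leaves C7 untouched.

Step 11
Reactants: 15 ethyl (4E,7S)-7-methoxydodec-4-enoate
Product: 16 (4E,7S)-7-methoxydodec-4-enoic acid
Conditions: LiOH (3 equiv), THF/MeOH/H2O, rt; then 1 M HCl to pH 3
Reagents that add atoms: lithium hydroxide [Li+].[OH-]
Why: Saponification by acyl–oxygen cleavage, which touches neither the isolated (E)-alkene nor the remote methyl ether.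

**Amine fragment**

Step 12
Reactants: 17 2-(prop-2-yn-1-yl)isoindoline-1,3-dione (N-propargylphthalimide)
Product: 18 2-(3-chloroprop-2-yn-1-yl)isoindoline-1,3-dione
Conditions: NCS (1.3 equiv), AgOAc (10 mol %), acetone, 50 °C, dark
Reagents that add atoms: N-chlorosuccinimide O=C1CCC(=O)N1Cl
Why: Electrophilic chlorination of the terminal alkyne through a silver acetylide, under conditions the imide tolerates.

Step 13
Reactants: 18 2-(3-chloroprop-2-yn-1-yl)isoindoline-1,3-dione
Product: 19 2-[(2Z)-2-bromo-3-chloroprop-2-en-1-yl]isoindoline-1,3-dione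
Conditions: LiBr (2 equiv), Pd(OAc)2 (5 mol %), AcOH, rt → 40 °C
Reagents that add atoms: lithium bromide [Li+].[Br-]
Why: Palladium-catalysed hydrobromination of a 1-haloalkyne by anti-bromopalladation (bromide attacks the internal carbon opposite the metal) and protonolysis of the C–Pd bond with retention, which puts Br on C2 cis to Cl.

Step 14
Reactants: 19 2-[(2Z)-2-bromo-3-chloroprop-2-en-1-yl]isoindoline-1,3-dione
Product: 20 (2Z)-2-bromo-3-chloroprop-2-en-1-amine
Conditions: N2H4·H2O (1.5 equiv), EtOH, 60 °C; filter; acid–base extraction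
Reagents that add atoms: none
Why: Ing–Manske hydrazinolysis of the Gabriel imide frees the primary amine, and the vinylic halides are inert to hydrazine.

**Assembly**

Step 15
Reactants: 16 (4E,7S)-7-methoxydodec-4-enoic acid; 20 (2Z)-2-bromo-3-chloroprop-2-en-1-amine
Product: 22 (4E,7S)-N-[(2Z)-2-bromo-3-chloroprop-2-en-1-yl]-7-methoxydodec-4-enamide, via benzotriazolyl ester 21 (not isolated)
Conditions: DIC (1.2 equiv), HOBt (1.2 equiv), CH2Cl2, 0 °C → rt
Reagents that add atoms: none
Why: Carbodiimide/HOBt amide coupling through the active ester, with no stereocentre α to the activated carbonyl.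

Step 16
Reactants: 22 (4E,7S)-N-[(2Z)-2-bromo-3-chloroprop-2-en-1-yl]-7-methoxydodec-4-enamide
Product: 23 (4E,7S)-N-[(2E)-3-chloro-2-(4,4,5,5-tetramethyl-1,3,2-dioxaborolan-2-yl)prop-2-en-1-yl]-7-methoxydodec-4-enamide
Conditions: B2pin2 (1.2 equiv), PdCl2(PPh3)2 (3 mol %), PPh3 (6 mol %), KOPh (1.5 equiv), toluene, 50 °C
Reagents that add atoms: bis(pinacolato)diboron CC1(C)OB(OC1(C)C)B1OC(C)(C)C(C)(C)O1
Why: Miyaura borylation of an alkenyl bromide, in which zerovalent palladium inserts into C–Br far faster than into C–Cl and boron replaces bromine with retention (the descriptor changes to E only through CIP priorities).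

Step 17
Reactants: 23 (4E,7S)-N-[(2E)-3-chloro-2-(4,4,5,5-tetramethyl-1,3,2-dioxaborolan-2-yl)prop-2-en-1-yl]-7-methoxydodec-4-enamide; 8 (6S)-2-iodo-3,6-dimethylcyclohex-2-en-1-one
Product: 24 (4E,7S)-N-[(2E)-3-chloro-2-[(5S)-2,5-dimethyl-6-oxocyclohex-1-en-1-yl]prop-2-en-1-yl]-7-methoxydodec-4-enamide
Conditions: Pd(PhCN)2Cl2 (5 mol %), AsPh3 (20 mol %), Ag2O (1.5 equiv), THF/H2O (8:1), rt, dark
Reagents that add atoms: none
Why: Suzuki–Miyaura coupling of an α-iodoenone with an alkenyl boronate, promoted by Ag2O without soluble base so the α'-stereocentre is not epimerised, with retention of olefin geometry and a triphenylarsine–palladium catalyst that does not activate the vinyl chloride.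

**Compound list**
1 | propanal | CCC=O | starting material
2 | methyl vinyl ketone (but-3-en-2-one) | CC(=O)C=C | starting material
3 | (2S)-2-methyl-5-oxohexanal | O=C[C@@H](C)CCC(C)=O | intermediate
4 | (4S)-3-hydroxy-4-methylcyclohexan-1-one (aldol adduct, C3 epimers) | C[C@H]1CCC(=O)CC1O | intermediate
5 | (4S)-4-methylcyclohex-2-en-1-one | C[C@H]1CCC(=O)C=C1 | intermediate
6 | (4S)-1,4-dimethylcyclohex-2-en-1-ol (C1 epimers) | C[C@H]1CCC(C)(O)C=C1 | intermediate
7 | (6S)-3,6-dimethylcyclohex-2-en-1-one | C[C@H]1CCC(C)=CC1=O | intermediate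
8 | (6S)-2-iodo-3,6-dimethylcyclohex-2-en-1-one | C[C@H]1CCC(C)=C(I)C1=O | intermediate
9 | methyl 3-oxooctanoate | CCCCCC(=O)CC(=O)OC | starting material
10 | methyl (3S)-3-hydroxyoctanoate | CCCCC[C@H](O)CC(=O)OC | intermediate
11 | methyl (3S)-3-methoxyoctanoate | CCCCC[C@H](OC)CC(=O)OC | intermediate
12 | (3S)-3-methoxyoctanal | CCCCC[C@H](OC)CC=O | intermediate
13 | (5S)-5-methoxydec-1-en-3-ol (C3 epimers) | CCCCC[C@H](OC)CC(O)C=C | intermediate
14 | 1-ethoxy-1-[(5S)-5-methoxydec-1-en-3-yloxy]ethene (ketene acetal) | CCCCC[C@H](OC)CC(OC(=C)OCC)C=C | intermediate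
15 | ethyl (4E,7S)-7-methoxydodec-4-enoate | CCCCC[C@@H](C/C=C/CCC(=O)OCC)OC | intermediate
16 | (4E,7S)-7-methoxydodec-4-enoic acid | CCCCC[C@@H](C/C=C/CCC(=O)O)OC | intermediate
17 | 2-(prop-2-yn-1-yl)isoindoline-1,3-dione | C#CCN1C(=O)c2ccccc2C1=O | starting material
18 | 2-(3-chloroprop-2-yn-1-yl)isoindoline-1,3-dione | ClC#CCN1C(=O)c2ccccc2C1=O | intermediate
19 | 2-[(2Z)-2-bromo-3-chloroprop-2-en-1-yl]isoindoline-1,3-dione | Cl/C=C(\Br)CN1C(=O)c2ccccc2C1=O | intermediate
20 | (2Z)-2-bromo-3-chloroprop-2-en-1-amine | NC/C(Br)=C/Cl | intermediate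
21 | 1H-benzotriazol-1-yl (4E,7S)-7-methoxydodec-4-enoate | CCCCC[C@@H](C/C=C/CCC(=O)On1nnc2ccccc12)OC | intermediate
22 | (4E,7S)-N-[(2Z)-2-bromo-3-chloroprop-2-en-1-yl]-7-methoxydodec-4-enamide | CCCCC[C@@H](C/C=C/CCC(=O)NC/C(Br)=C/Cl)OC | intermediate
23 | (4E,7S)-N-[(2E)-3-chloro-2-(4,4,5,5-tetramethyl-1,3,2-dioxaborolan-2-yl)prop-2-en-1-yl]-7-methoxydodec-4-enamide | CCCCC[C@@H](C/C=C/CCC(=O)NC/C(=C/Cl)B1OC(C)(C)C(C)(C)O1)OC | intermediate
24 | (4E,7S)-N-[(2E)-3-chloro-2-[(5S)-2,5-dimethyl-6-oxocyclohex-1-en-1-yl]prop-2-en-1-yl]-7-methoxydodec-4-enamide | CCCCC[C@@H](C/C=C/CCC(=O)NC/C(=C/Cl)C1=C(C)CC[C@H](C)C1=O)OC | target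

**Step count**
Total: 17 steps. Longest linear sequence: 9 steps (6–11, then 15–17); the ring branch (1–5) and the amine branch (12–14) run in parallel.

**Three steps most likely to fail, with fallbacks**

Step 13 (anti-hydrobromination of the chloroalkyne) may give regio- or stereoisomer mixtures or double addition. The fallback sets out from 17 and bypasses 18. Syn-bromoboration of the terminal alkyne with BBr3 (CH2Cl2, −78 °C → rt; then H2O) puts bromine on the internal carbon and boron on the terminal carbon, cis to each other, giving [(1Z)-2-bromo-3-(1,3-dioxoisoindolin-2-yl)prop-1-en-1-yl]boronic acid F1. Chlorodeboronation with NCS and Et3N in MeCN (ipso substitution with retention) replaces boron by chlorine and comes back to the route at 19.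

Step 16 (borylation of the bromo-chloro-allyl amide) may suffer protodehalogenation or homocoupling. The fallback sets out from 22. Stannylation with Me3SnSnMe3 and Pd(PPh3)4 in toluene at 80 °C gives (4E,7S)-N-[(2Z)-3-chloro-2-(trimethylstannyl)prop-2-en-1-yl]-7-methoxydodec-4-enamide F2. Base-free Stille coupling of F2 with 8 (Pd2(dba)3, AsPh3, CuI, NMP, rt → 50 °C) comes back to the route at 24.

Step 17 (coupling at the hindered tetrasubstituted iodoenone) may stall. The fallback sets out from 5 and makes the ring–vinyl bond before the 3-methyl group is present: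
- Iodination of 5 (I2, pyridine/CH2Cl2) gives (4S)-2-iodo-4-methylcyclohex-2-en-1-one F3.
- Coupling of F3 with 23 under the step 17 conditions gives (4E,7S)-N-[(2E)-3-chloro-2-[(3S)-3-methyl-6-oxocyclohex-1-en-1-yl]prop-2-en-1-yl]-7-methoxydodec-4-enamide F4.
- MeLi (2.5 equiv) with CeCl3 in THF at −78 °C adds 1,2 to give (4E,7S)-N-[(2E)-3-chloro-2-[(3S)-6-hydroxy-3,6-dimethylcyclohex-1-en-1-yl]prop-2-en-1-yl]-7-methoxydodec-4-enamide F5.
- Oxidative 1,3-transposition of F5 with pyridinium chlorochromate (C5H5NH)[CrO3Cl] in CH2Cl2 comes back to the route at 24.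

**Further compounds**
F1 | step 13 | [(1Z)-2-bromo-3-(1,3-dioxoisoindolin-2-yl)prop-1-en-1-yl]boronic acid | OB(O)/C=C(\Br)CN1C(=O)c2ccccc2C1=O
F2 | step 16 | (4E,7S)-N-[(2Z)-3-chloro-2-(trimethylstannyl)prop-2-en-1-yl]-7-methoxydodec-4-enamide | CCCCC[C@@H](C/C=C/CCC(=O)NC/C(=C/Cl)[Sn](C)(C)C)OC
F3 | step 17 | (4S)-2-iodo-4-methylcyclohex-2-en-1-one | C[C@H]1CCC(=O)C(I)=C1
F4 | step 17 | (4E,7S)-N-[(2E)-3-chloro-2-[(3S)-3-methyl-6-oxocyclohex-1-en-1-yl]prop-2-en-1-yl]-7-methoxydodec-4-enamide | CCCCC[C@@H](C/C=C/CCC(=O)NC/C(=C/Cl)C1=C[C@@H](C)CCC1=O)OC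
F5 | step 17 | (4E,7S)-N-[(2E)-3-chloro-2-[(3S)-6-hydroxy-3,6-dimethylcyclohex-1-en-1-yl]prop-2-en-1-yl]-7-methoxydodec-4-enamide (carbinol epimers) | CCCCC[C@@H](C/C=C/CCC(=O)NC/C(=C/Cl)C1=C[C@@H](C)CCC1(C)O)OC
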